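In the zeta run X came far more slowly late than early, 0.514 mM/min between 50.0 s and 120 s against 3.36 mM/min in the first 10.0 s, although Q rose from 32.3% to 95.8% of the charge.

- zeta: Q 40 mM (in portions, 3); L 2 µM; run made earlier; portions every 30 s
- flask: Q 20 mM (in portions, 3); L 2.0 µM; time 6.0 min; the portions of Q follow each other after 30 s, the first at the start

zeta run (percent of the Q charged)

| time / s | Q / % | X / % |
|---|---|---|
| 10.0 | 32.3 | 1.4 |
| 20.0 | 31.2 | 1.8 |
| 50.0 | 63.1 | 3.3 |
| 120 | 95.8 | 4.8 |

(standard deviation of a reading: 0.3 percentage points)

- the species in which most of what was charged as Q, at 6.0 min sits (Q / X)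
- the largest share itself, whichever of these holds it, in percent of the Q charged

- percentages count the whole charge, also what has not yet gone in

So I expected this flask to end with Q left over and X standing still, and I asked how fast it would get there. The portions stand on the shortest rung of the ladder: the last goes in at 60.0 s. The slowing comes next. Between 50.0 s and 120 s in the zeta run, cX rose by 0.685 mM per factor e of elapsed time. I call this reading the age gain: a rate falling as one over the elapsed time. Between 20.0 s and 50.0 s the same reckoning gave 0.655 mM, though each reading carries 0.3 percentage points. The use of Q stands on the slowest rung: at the rate the age gain gives at 120 s, the 20 mM of this flask would last 58.4 min, far longer than the 6.0 min asked, so I expected Q to keep most.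

With the same 2.0 µM of L, I took X as near zero order in Q and let this flask follow the zeta run. Starting from 1.92 mM at 120 s and adding the age gain times 1.10, I reached 2.67 mM of X. That is 13.4% of the charge, leaving 86.6% as Q.

The forecast, which read the slowing as “strong product inhibition with near zero order in Q”, put 83% in Q, with a range of 79% to 88%.

The flask gave 86.7% as Q, against my 86.6%.

    Q + L → X + L, rate k1*[Q]*[L]/(1 + ([Q]/Km1) + ([Q]/Ksi1)^2) (0.423 mM, 14.5 mM, k = 67400 /M/s)
    Q + L → J (k = 0.365 /M/s)
    2 L → E (k = 10200 /M/s)

At 6.00 min, L stood at 1.55% of its charge. X reached 2.66 mM, against the 2.67 mM reckoned from the age gain. The same age gain, 0.685 mM, put on the neighbour flask charged with 5.0 mM of Q, gives 53.5% of that charge as X. That neighbour flask ended with X holding most, at 59.8%.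

(The data were computed on assumed constants, and the scatter is random.)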